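**Strategy.** Everything rests on disconnecting the bond between C7, the methyl-bearing sp2 carbon of the (E)-C6=C7 olefin, and C8, the acetoxy carbon: an allylic carbinol that the C9 methylene insulates from the alkylidene butyrolactone ring, the retron of an alkenylmetal–aldehyde addition. A catalytic asymmetric Nozaki–Hiyama–Kishi coupling of alkenyl iodide 11 (carrying the angelate and the (2Z,6E)-diene) with lactone aldehyde 23 (C12 silyl-protected, C12/C13 from 2-deoxy-D-ribonolactone) forms C7–C8 and sets C8 (S) by ligand control in one operation, leaving esters, lactone and olefin geometries untouched. Acetylation and desilylation then complete the target.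

Key step: step 14

Numbering used: C1 is the OCH2 carbon bearing the angelate, C3 and C7 carry the methyl groups, C8 carries the acetate, C9 is the CH2, C10 the exocyclic =CH, C11 the ring carbon next to the lactone carbonyl, C12 the ring carbon with OH, C13 the ring carbon with the 2-methylprop-1-enyl group.

Assumption: 2-deoxy-D-ribono-1,4-lactone (12) is purchased (otherwise one bromine-water oxidation from 2-deoxy-D-ribose); the oxazoline–sulfonamide ligand of step 14 is a known, readily made compound and is treated as a reagent.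

Assumption: the (R)-ligand is taken to deliver the alkenyl group to the Re face of the aldehyde (8S); if a model coupling shows the opposite sense, its antipode from L-valinol is used.

Layout: steps 1–5 make the alkenyl iodide 11, steps 6–13 make the aldehyde 23, steps 14–16 join them and finish.

Step 1
Reactants: 1 pent-3-yn-1-ol
Product: 2 5-iodopent-2-yne
Conditions: I2, PPh3, imidazole, CH2Cl2, 0 °C to rt
Reagents that add atoms: iodine, II
Why: Appel-type iodination of the primary alcohol through its alkoxyphosphonium iodide proceeds by SN2 displacement and leaves the internal alkyne untouched.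

Step 2
Reactants: 3 but-2-yn-1-ol
Product: 5 (Z)-3-iodobut-2-en-1-ol, via cyclic sodium alkenylaluminate 4 (not isolated)
Conditions: NaAlH2(OCH2CH2OMe)2, THF, 0 °C to rt; then I2, THF, −78 to 0 °C
Reagents that add atoms: iodine, II
Why: Hydroxyl-directed trans-hydroalumination of the propargylic alcohol places aluminium on C3 cis to the CH2O group in a five-membered aluminate, and iodinolysis of the C–Al bond with retention gives the (Z)-iodide.

Step 3
Reactants: 2 5-iodopent-2-yne; 5 (Z)-3-iodobut-2-en-1-ol
Product: 7 (Z)-3-methyloct-2-en-6-yn-1-ol, via pent-3-yn-1-ylzinc iodide 6 (not isolated)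
Conditions: 2 (2 equiv), Zn dust, LiCl, THF, 40 °C; then 5, Pd(OAc)2 (2 mol %), SPhos (4 mol %), THF, rt
Reagents that add atoms: none
Why: Negishi sp3–sp2 cross-coupling, in which zinc inserts into the primary C–I bond and the palladium-catalysed coupling with the alkenyl iodide retains the (Z)-geometry while the alkylzinc tolerates the free hydroxyl.

Step 4
Reactants: 7 (Z)-3-methyloct-2-en-6-yn-1-ol
Product: 9 (2Z,6E)-7-iodo-3-methylocta-2,6-dien-1-ol, via O-zirconated alkenylzirconocene chloride 8 (not isolated)
Conditions: Cp2Zr(H)Cl (3 equiv), THF, rt to 40 °C; then I2, THF, 0 °C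
Reagents that add atoms: iodine, II
Why: Hydrozirconation–iodination, in which syn addition of Zr–H to the methyl alkyne is equilibrated by excess hydride to the isomer with zirconium on the methyl-bearing carbon and iodinolysis with retention gives the (E)-2-iodoalkene, the first equivalent of reagent only capping the hydroxyl as its zirconium alkoxide.

Step 5
Reactants: 9 (2Z,6E)-7-iodo-3-methylocta-2,6-dien-1-ol; 10 angelic acid
Product: 11 (2Z,6E)-7-iodo-3-methylocta-2,6-dien-1-yl (Z)-2-methylbut-2-enoate
Conditions: PPh3, DIAD, THF, 0 °C to rt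
Reagents that add atoms: none
Why: Mitsunobu esterification activates the primary allylic alcohol and not the acid, so the carboxylate attacks by SN2 and the (Z)-angelate cannot isomerise to tiglate as it may through an activated acyl derivative.

Step 6
Reactants: 12 2-deoxy-D-ribono-1,4-lactone
Product: 13 (4S,5R)-4-[(tert-butyldimethylsilyl)oxy]-5-{[(tert-butyldimethylsilyl)oxy]methyl}oxolan-2-one
Conditions: TBSCl, imidazole, DMF, rt
Reagents that add atoms: tert-butyldimethylsilyl chloride, CC(C)(C)[Si](C)(C)Cl
Why: Standard imidazole-promoted silylation of both hydroxyls, the two sugar stereocentres (4S,5R) being carried unchanged to become C12 and C13 of the target.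

Step 7
Reactants: 13 bis-silyl lactone
Product: 14 (4S,5R)-4-[(tert-butyldimethylsilyl)oxy]-5-(hydroxymethyl)oxolan-2-one
Conditions: TFA/H2O/THF (1:1:4), 0 °C
Reagents that add atoms: none
Why: Acid-catalysed solvolysis removes the unhindered primary silyl ether much faster than the secondary one, the usual selective desilylation of bis-silylated deoxyribose derivatives.

Step 8
Reactants: 14 primary alcohol
Product: 15 (2S,3S)-3-[(tert-butyldimethylsilyl)oxy]-5-oxooxolane-2-carbaldehyde
Conditions: Dess–Martin periodinane, NaHCO3, CH2Cl2, 0 °C to rt; used crude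
Reagents that add atoms: none
Why: Dess–Martin oxidation under buffered, non-basic conditions gives the α-oxygenated aldehyde without epimerising C13 or eliminating the β-silyloxy group.

Step 9
Reactants: 15 aldehyde
Product: 16 (4S,5R)-4-[(tert-butyldimethylsilyl)oxy]-5-(2-methylprop-1-en-1-yl)oxolan-2-one
Conditions: iPrPPh3I, KN(SiMe3)2, THF, 0 °C; then 15, −78 to 0 °C
Reagents that add atoms: isopropyltriphenylphosphonium iodide, CC(C)[P+](c1ccccc1)(c1ccccc1)c1ccccc1.[I-]
Why: Wittig olefination with the non-stabilised isopropylidene ylide converts the aldehyde into the 2-methylprop-1-enyl group far faster at −78 °C than the ylide attacks the lactone or enolises the aldehyde, as in olefinations of protected dialdofuranoses.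

Step 10
Reactants: 16 lactone; 17 3-[(tert-butyldimethylsilyl)oxy]propanal
Product: 19 (4S,5R)-4-[(tert-butyldimethylsilyl)oxy]-3-{3-[(tert-butyldimethylsilyl)oxy]-1-hydroxypropyl}-5-(2-methylprop-1-en-1-yl)oxolan-2-one (epimers at C11 and C10), via lithium enolate 18 (not isolated)
Conditions: LiN(iPr)2, THF, −78 °C; then 17, −78 °C; aq. NH4Cl at −78 °C
Reagents that add atoms: none
Why: Aldol addition of the lactone lithium enolate, kept at −78 °C so that the poor silyloxide leaving group at C12 is not expelled, gives the β-hydroxy lactone whose two new stereocentres (expected trans at C11 to the C12 silyloxy group, unselective at C10) are both erased in the next step.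

Step 11
Reactants: 19 aldol adducts
Product: 21 (3E,4S,5R)-4-[(tert-butyldimethylsilyl)oxy]-3-{3-[(tert-butyldimethylsilyl)oxy]propylidene}-5-(2-methylprop-1-en-1-yl)oxolan-2-one, via aldol mesylate 20 (not isolated)
Conditions: MsCl, Et3N, CH2Cl2, 0 °C; then DBU, 0 °C to rt
Reagents that add atoms: none
Why: Mesylation and E1cB elimination through the lactone enolate, which expels mesylate and not the C12 silyloxide, should converge all aldol epimers on the alkylidene lactone with the chain anti to the carbonyl, the (E)-isomer usually favoured in such condensations, any (Z)-isomer being removed by chromatography.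

Step 12
Reactants: 21 bis-silyl alkylidene lactone
Product: 22 (3E,4S,5R)-4-[(tert-butyldimethylsilyl)oxy]-3-(3-hydroxypropylidene)-5-(2-methylprop-1-en-1-yl)oxolan-2-one
Conditions: HF·pyridine, pyridine, THF, 0 °C
Reagents that add atoms: none
Why: Buffered fluoride desilylation cleaves the primary silyl ether selectively over the hindered secondary allylic one on the ring.

Step 13
Reactants: 22 homoallylic alcohol
Product: 23 (3E)-3-[(4S,5R)-4-[(tert-butyldimethylsilyl)oxy]-5-(2-methylprop-1-en-1-yl)-2-oxooxolan-3-ylidene]propanal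
Conditions: Dess–Martin periodinane, NaHCO3, CH2Cl2, 0 °C; short silica pad, used at once
Reagents that add atoms: none
Why: Dess–Martin oxidation of the homoallylic alcohol under buffered neutral conditions should give the β,γ-unsaturated aldehyde without enolising the doubly activated C9 methylene.

Step 14
Reactants: 23 lactone aldehyde; 11 alkenyl iodide (1.3 equiv)
Product: 24 (2Z,6E,8S)-8-hydroxy-3,7-dimethyl-10-[(3E,4S,5R)-4-[(tert-butyldimethylsilyl)oxy]-5-(2-methylprop-1-en-1-yl)-2-oxooxolan-3-ylidene]deca-2,6-dien-1-yl (Z)-2-methylbut-2-enoate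
Conditions: CrCl2 (15 mol %), (R)-N-[2-(4-isopropyl-4,5-dihydrooxazol-2-yl)-6-methylphenyl]methanesulfonamide (17 mol %), 1,8-bis(dimethylamino)naphthalene (17 mol %), NiCl2(2,9-dimethyl-1,10-phenanthroline) (2 mol %), Mn powder (2 equiv), Cp2ZrCl2 (1.2 equiv), LiCl (2 equiv), MeCN, rt
Reagents that add atoms: none
Why: Zerovalent nickel inserts into the C–I bond of 11 with retention of the (E)-geometry and passes the alkenyl group to trivalent chromium bound to the chiral oxazoline–sulfonamide, the alkenylchromium adds to the aldehyde of 23 to form the C7–C8 bond, Cp2ZrCl2 frees the alkoxide from chromium and Mn returns chromium to the divalent state. The closest known reaction type is the catalytic asymmetric Nozaki–Hiyama–Kishi alkenylation of aldehydes, used here as a fragment union. No ring is closed in this step. The new stereocentre C8 is controlled by the ligand on chromium, which has to deliver the alkenyl group to the Re face of the aldehyde to give 8S; C12 and C13 lie four and five bonds away across the rigid C10=C11 olefin and should exert no useful bias, so the ligand antipode decides the outcome and the sense of induction is checked on 24 by Mosher ester analysis. The step needs chemoselectivity for the aldehyde over the lactone, the angelate and the enoate-type olefins, which the weakly basic, carbonyl-selective organochromium secures, and it needs the doubly activated C9 methylene of 23 to escape enolisation, which the near-neutral medium and room temperature favour.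

Step 15
Reactants: 24 allylic alcohol
Product: 25 (2Z,6E,8S)-8-acetoxy-3,7-dimethyl-10-[(3E,4S,5R)-4-[(tert-butyldimethylsilyl)oxy]-5-(2-methylprop-1-en-1-yl)-2-oxooxolan-3-ylidene]deca-2,6-dien-1-yl (Z)-2-methylbut-2-enoate
Conditions: Ac2O, pyridine, DMAP (cat.), CH2Cl2, 0 °C
Reagents that add atoms: acetic anhydride, CC(=O)OC(C)=O
Why: DMAP-catalysed acylation of the only free hydroxyl (C8, C12 still being silylated) proceeds with retention under amine bases too weak to trigger vinylogous elimination of the new allylic acetate.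

Step 16
Reactants: 25 silyl ether
Product: 26 CNP0201198.1, (2Z,6E,8S)-8-acetoxy-3,7-dimethyl-10-[(3E,4S,5R)-4-hydroxy-5-(2-methylprop-1-en-1-yl)-2-oxooxolan-3-ylidene]deca-2,6-dien-1-yl (Z)-2-methylbut-2-enoate
Conditions: HF·pyridine, pyridine, THF, 0 °C to rt
Reagents that add atoms: none
Why: Acidic fluoride desilylation frees the C12 hydroxyl without the basic fluoride conditions that could eliminate the C8 acetate through the C9 vinylogous enolate, migrate acyl groups or isomerise the angelate.

**Compound list**

1 | pent-3-yn-1-ol | CC#CCCO | starting material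
2 | 5-iodopent-2-yne | CC#CCCI | intermediate
3 | but-2-yn-1-ol | CC#CCO | starting material
4 | cyclic sodium alkenylaluminate (sodium 2,2-bis(2-methoxyethoxy)-3-methyl-2,5-dihydro-1,2-oxaaluminol-2-uide) | CC1=CCO[Al-]1(OCCOC)OCCOC.[Na+] | intermediate (not isolated)
5 | (Z)-3-iodobut-2-en-1-ol | OC/C=C(/C)I | intermediate
6 | pent-3-yn-1-ylzinc iodide | CC#CCC[Zn]I | intermediate (not isolated)
7 | (Z)-3-methyloct-2-en-6-yn-1-ol | OC/C=C(/C)CCC#CC | intermediate
8 | O-zirconated (2Z,6E)-alkenylzirconocene chloride: Cp2Zr(Cl) on O1 and on C7 of the 3-methylocta-2,6-dienyl chain | Cl[Zr](C1C=CC=C1)(C1C=CC=C1)OC/C=C(/C)CC/C=C(\C)[Zr](Cl)(C1C=CC=C1)C1C=CC=C1 | intermediate (not isolated)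
9 | (2Z,6E)-7-iodo-3-methylocta-2,6-dien-1-ol | OC/C=C(/C)CC/C=C(\C)I | intermediate
10 | angelic acid, (Z)-2-methylbut-2-enoic acid | C/C=C(/C)C(=O)O | starting material
11 | (2Z,6E)-7-iodo-3-methylocta-2,6-dien-1-yl (Z)-2-methylbut-2-enoate | C/C=C(/C)C(=O)OC/C=C(/C)CC/C=C(\C)I | intermediate
12 | 2-deoxy-D-ribono-1,4-lactone, (4S,5R)-4-hydroxy-5-(hydroxymethyl)oxolan-2-one | OC[C@H]1OC(=O)C[C@@H]1O | starting material
13 | (4S,5R)-4-[(tert-butyldimethylsilyl)oxy]-5-{[(tert-butyldimethylsilyl)oxy]methyl}oxolan-2-one | CC(C)(C)[Si](C)(C)OC[C@H]1OC(=O)C[C@@H]1O[Si](C)(C)C(C)(C)C | intermediate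
14 | (4S,5R)-4-[(tert-butyldimethylsilyl)oxy]-5-(hydroxymethyl)oxolan-2-one | OC[C@H]1OC(=O)C[C@@H]1O[Si](C)(C)C(C)(C)C | intermediate
15 | (2S,3S)-3-[(tert-butyldimethylsilyl)oxy]-5-oxooxolane-2-carbaldehyde | O=C[C@H]1OC(=O)C[C@@H]1O[Si](C)(C)C(C)(C)C | intermediate
16 | (4S,5R)-4-[(tert-butyldimethylsilyl)oxy]-5-(2-methylprop-1-en-1-yl)oxolan-2-one | CC(C)=C[C@H]1OC(=O)C[C@@H]1O[Si](C)(C)C(C)(C)C | intermediate
17 | 3-[(tert-butyldimethylsilyl)oxy]propanal | O=CCCO[Si](C)(C)C(C)(C)C | starting material
18 | lithium enolate of 16 | CC(C)=C[C@H]1OC(O[Li])=C[C@@H]1O[Si](C)(C)C(C)(C)C | intermediate (not isolated)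
19 | (4S,5R)-4-[(tert-butyldimethylsilyl)oxy]-3-{3-[(tert-butyldimethylsilyl)oxy]-1-hydroxypropyl}-5-(2-methylprop-1-en-1-yl)oxolan-2-one, epimers at C11 and C10 | CC(C)=C[C@H]1OC(=O)C(C(O)CCO[Si](C)(C)C(C)(C)C)[C@@H]1O[Si](C)(C)C(C)(C)C | intermediate
20 | methanesulfonate of 19 at the side-chain carbinol | CC(C)=C[C@H]1OC(=O)C(C(OS(C)(=O)=O)CCO[Si](C)(C)C(C)(C)C)[C@@H]1O[Si](C)(C)C(C)(C)C | intermediate (not isolated)
21 | (3E,4S,5R)-4-[(tert-butyldimethylsilyl)oxy]-3-{3-[(tert-butyldimethylsilyl)oxy]propylidene}-5-(2-methylprop-1-en-1-yl)oxolan-2-one | CC(C)(C)[Si](C)(C)OCC/C=C1/C(=O)O[C@H](C=C(C)C)[C@H]1O[Si](C)(C)C(C)(C)C | intermediate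
22 | (3E,4S,5R)-4-[(tert-butyldimethylsilyl)oxy]-3-(3-hydroxypropylidene)-5-(2-methylprop-1-en-1-yl)oxolan-2-one | OCC/C=C1/C(=O)O[C@H](C=C(C)C)[C@H]1O[Si](C)(C)C(C)(C)C | intermediate
23 | (3E)-3-[(4S,5R)-4-[(tert-butyldimethylsilyl)oxy]-5-(2-methylprop-1-en-1-yl)-2-oxooxolan-3-ylidene]propanal | O=CC/C=C1/C(=O)O[C@H](C=C(C)C)[C@H]1O[Si](C)(C)C(C)(C)C | intermediate
24 | (2Z,6E,8S)-8-hydroxy-3,7-dimethyl-10-[(3E,4S,5R)-4-[(tert-butyldimethylsilyl)oxy]-5-(2-methylprop-1-en-1-yl)-2-oxooxolan-3-ylidene]deca-2,6-dien-1-yl (Z)-2-methylbut-2-enoate | C/C=C(/C)C(=O)OC/C=C(/C)CC/C=C(\C)[C@H](C/C=C1/C(=O)O[C@H](C=C(C)C)[C@H]1O[Si](C)(C)C(C)(C)C)O | intermediate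
25 | (2Z,6E,8S)-8-acetoxy-3,7-dimethyl-10-[(3E,4S,5R)-4-[(tert-butyldimethylsilyl)oxy]-5-(2-methylprop-1-en-1-yl)-2-oxooxolan-3-ylidene]deca-2,6-dien-1-yl (Z)-2-methylbut-2-enoate | C/C=C(/C)C(=O)OC/C=C(/C)CC/C=C(\C)[C@H](C/C=C1/C(=O)O[C@H](C=C(C)C)[C@H]1O[Si](C)(C)C(C)(C)C)OC(C)=O | intermediate
26 | CNP0201198.1, (2Z,6E,8S)-8-acetoxy-3,7-dimethyl-10-[(3E,4S,5R)-4-hydroxy-5-(2-methylprop-1-en-1-yl)-2-oxooxolan-3-ylidene]deca-2,6-dien-1-yl (Z)-2-methylbut-2-enoate | C/C=C(/C)C(=O)OC/C=C(/C)CC/C=C(\C)[C@H](C/C=C1/C(=O)O[C@H](C=C(C)C)[C@H]1O)OC(C)=O | target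

**Totals.** 16 steps in all; the longest linear sequence is 11 steps (12 to 26, steps 6–16).

**Steps most likely to fail**

Step 14. The alkenyl transfer may occur with poor facial selectivity if ligand control is weak, and the skipped aldehyde may be partly lost by enolisation. Fallback: setting out from 23 and 11, the coupling is run without chiral ligand (CrCl2 in excess, NiCl2 1 mol %, DMSO, rt) to give the C8-epimeric alcohols F1. These are oxidised with Dess–Martin periodinane/NaHCO3 to the cross-conjugated ketone F2. Reduction with (R)-2-methyl-CBS-oxazaborolidine and catecholborane in toluene at −78 °C then sets 8S by reagent control (the 2-methylalkenyl group acting as the large substituent), and the route is rejoined at 24.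

Step 11. The elimination may give the alkylidene with poor E/Z control, or the base may move the exocyclic double bond. Fallback: setting out from 16, one-flask O-phosphorylation and 1,3-phosphoryl shift (LiN(iPr)2 2.2 equiv, ClP(O)(OEt)2, THF, −78 °C to rt) gives the α-phosphono lactone F3. A Horner–Wadsworth–Emmons olefination of F3 with 17 under LiCl/DBU in MeCN, conditions that favour the (E)-alkylidene lactone, rejoins the route at 21 and bypasses 19 and the elimination.

Step 9. The basic ylide may epimerise the aldehyde α-carbon, eliminate the β-silyloxy group, or attack the lactone carbonyl. Fallback: setting out from 15, a non-basic methylenation (Zn, CH2I2, TiCl4, THF, 0 °C) gives (4S,5R)-4-[(tert-butyldimethylsilyl)oxy]-5-vinyloxolan-2-one F4. Cross-metathesis of F4 with 2-methyl-2-butene as solvent, catalysed by the second-generation Grubbs catalyst RuCl2(=CHPh)(PCy3)(H2IMes) at 40 °C, installs the trisubstituted olefin and rejoins the route at 16.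

Further compounds
F1 | step 14 | C8-epimeric mixture of alcohol 24 (8RS) | C/C=C(/C)C(=O)OC/C=C(/C)CC/C=C(\C)C(O)C/C=C1/C(=O)O[C@H](C=C(C)C)[C@H]1O[Si](C)(C)C(C)(C)C
F2 | step 14 | 8-oxo analogue of 24, (2Z,6E)-3,7-dimethyl-8-oxo-10-[(3E,4S,5R)-4-[(tert-butyldimethylsilyl)oxy]-5-(2-methylprop-1-en-1-yl)-2-oxooxolan-3-ylidene]deca-2,6-dien-1-yl (Z)-2-methylbut-2-enoate | C/C=C(/C)C(=O)OC/C=C(/C)CC/C=C(\C)C(=O)C/C=C1/C(=O)O[C@H](C=C(C)C)[C@H]1O[Si](C)(C)C(C)(C)C
F3 | step 11 | diethyl [(4R,5R)-4-[(tert-butyldimethylsilyl)oxy]-5-(2-methylprop-1-en-1-yl)-2-oxooxolan-3-yl]phosphonate | CCOP(=O)(OCC)C1C(=O)O[C@H](C=C(C)C)[C@H]1O[Si](C)(C)C(C)(C)C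
F4 | step 9 | (4S,5R)-4-[(tert-butyldimethylsilyl)oxy]-5-vinyloxolan-2-one | C=C[C@H]1OC(=O)C[C@@H]1O[Si](C)(C)C(C)(C)C
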